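**Strategy.** The target is an all-equatorial trans-decalin (eudesmane locants: ring A = C1–C5 and C10, ring B = C5–C10), so both rings are unzipped to an open-chain epoxy-diene. In the key step Cp2TiCl opens a terminal oxirane (C4–C15) to a C4 radical that closes ring A by bonding to C5 of an E-C5=C10 alkene; the C10 radical then closes ring B on an isopropenyl group. One operation forms C4–C5 and C9–C10, sets C4, C5 and C10, and frees C15 as CH2OH. It exploits the trans C5-H/C10-CH3 fusion flanked by equatorial groups on C1, C4, C6 and C7: the imprint of anti addition across an E alkene in a chair–chair array.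

Key step: step 11

Remark on labels: C1–C15 are eudesmane locants (C14 = methyl on C10; C15 = carbon on C4; C11–C13 = three-carbon unit on C7); β is the face of the C10 methyl group.
Remark on the chemistry: the oxirane carbon of the epoxyhexene starting material becomes the planar C4 radical in the key step, so its configuration is inconsequential; the (R)-epoxide is assumed commercially available and is used only so that every intermediate is one stereoisomer.

Step 1
Reactants: 1 4-tert-butoxy-4-oxobutanoic acid (mono-tert-butyl succinate); 2 (4S)-4-benzyl-1,3-oxazolidin-2-one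
Product: 4 (4S)-4-benzyl-3-(4-tert-butoxy-4-oxobutanoyl)-1,3-oxazolidin-2-one, via mixed pivalic anhydride 3 (not isolated)
Conditions: PivCl, Et3N, THF, −20 °C; then 2, LiCl, −20 °C → rt
Reagents that add atoms: none
Why: Mixed-anhydride N-acylation of the oxazolidinone occurs at the unhindered succinyl carbonyl of 3 and leaves the tert-butyl ester untouched; no stereocenter is formed.

Step 2
Reactants: 5 but-2-yn-1-ol
Product: 6 but-2-ynal
Conditions: MnO2, CH2Cl2, rt
Reagents that add atoms: none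
Why: MnO2 oxidation of a propargylic alcohol stops cleanly at the volatile ynal, which is used as a solution; no stereocenter.

Step 3
Reactants: 4 (4S)-4-benzyl-3-(4-tert-butoxy-4-oxobutanoyl)-1,3-oxazolidin-2-one; 6 but-2-ynal
Product: 8 (4S)-4-benzyl-3-[(2S,3S)-2-(2-tert-butoxy-2-oxoethyl)-3-hydroxyhex-4-ynoyl]-1,3-oxazolidin-2-one, via dibutylboron (Z)-enolate 7 (not isolated)
Conditions: Bu2BOTf, iPr2NEt, CH2Cl2, −78 → 0 °C; then 6, −78 → 0 °C; H2O2, pH 7 buffer, MeOH
Reagents that add atoms: none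
Why: Evans syn-aldol reaction, in which the (Z)-boron enolate 7 reacts through a closed Zimmerman–Traxler chair on the face opposite the benzyl group of the (S)-auxiliary, so that C6 and C7 are set together as the syn (2S,3S) adduct.

Step 4
Reactants: 8 (4S)-4-benzyl-3-[(2S,3S)-2-(2-tert-butoxy-2-oxoethyl)-3-hydroxyhex-4-ynoyl]-1,3-oxazolidin-2-one
Product: 9 tert-butyl (3S,4S)-4-hydroxy-3-[methoxy(methyl)carbamoyl]hept-5-ynoate
Conditions: MeNH(OMe)·HCl, AlMe3, CH2Cl2, −10 → 0 °C; dilute aq. HCl work-up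
Reagents that add atoms: N,O-dimethylhydroxylamine hydrochloride CNOC.Cl
Why: Aluminium-amide transamidation (Weinreb amide formation) is accelerated by the free C6 alkoxide, spares the hindered tert-butyl ester and releases the auxiliary without touching C6 or C7.

Step 5
Reactants: 9 tert-butyl (3S,4S)-4-hydroxy-3-[methoxy(methyl)carbamoyl]hept-5-ynoate
Product: 10 tert-butyl (3S,4S)-3-[methoxy(methyl)carbamoyl]-4-(triethylsilyloxy)hept-5-ynoate
Conditions: TESCl, imidazole, DMF, 0 °C → rt
Reagents that add atoms: chlorotriethylsilane CC[Si](Cl)(CC)CC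
Why: Silyl ether formation on the secondary propargylic alcohol; no stereocenter is created or disturbed.

Step 6
Reactants: 10 tert-butyl (3S,4S)-3-[methoxy(methyl)carbamoyl]-4-(triethylsilyloxy)hept-5-ynoate
Product: 11 tert-butyl (3S,4S)-3-acetyl-4-(triethylsilyloxy)hept-5-ynoate
Conditions: MeMgBr, THF, −20 → 0 °C; aq. NH4Cl
Reagents that add atoms: methylmagnesium bromide C[Mg]Br
Why: Weinreb ketone synthesis, in which the chelated tetrahedral intermediate stops at the methyl ketone, the tert-butyl ester is too hindered to react at 0 °C and C7 is not epimerised.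

Step 7
Reactants: 11 tert-butyl (3S,4S)-3-acetyl-4-(triethylsilyloxy)hept-5-ynoate
Product: 12 tert-butyl (3R,4S)-3-(prop-1-en-2-yl)-4-(triethylsilyloxy)hept-5-ynoate
Conditions: Cp2Ti(μ-Cl)(μ-CH2)AlMe2, pyridine, THF/toluene, −40 → 0 °C
Reagents that add atoms: Tebbe reagent Cp2Ti(μ-Cl)(μ-CH2)AlMe2 C[Al-]1(C)C[Ti](C2C=CC=C2)(C2C=CC=C2)[Cl+]1
Why: Tebbe methylenation turns the ketone into the isopropenyl group under non-basic conditions, so the α-stereocenter C7 and the β-silyloxy group survive, and the ketone reacts before the ester and the alkyne at low temperature.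

Step 8
Reactants: 13 (2R)-2-(but-3-en-1-yl)oxirane
Product: 14 3-[(2R)-oxiran-2-yl]propanal
Conditions: O3, CH2Cl2, −78 °C; then PPh3, −78 °C → rt
Reagents that add atoms: ozone [O-][O+]=O
Why: Ozonolysis with reductive work-up cleaves the only C=C bond while the oxirane is inert to ozone, so the oxirane centre is carried through unchanged.

Step 9
Reactants: 12 tert-butyl (3R,4S)-3-(prop-1-en-2-yl)-4-(triethylsilyloxy)hept-5-ynoate; 14 3-[(2R)-oxiran-2-yl]propanal
Product: 17 tert-butyl (3R,4R,5E,7R)-7-hydroxy-6-methyl-9-[(2R)-oxiran-2-yl]-3-(prop-1-en-2-yl)-4-(triethylsilyloxy)non-5-enoate, via alkenylzirconocene chloride 15 (not isolated), via alkenyl(methyl)zinc 16 (not isolated)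
Conditions: Cp2Zr(H)Cl, CH2Cl2, rt; then Me2Zn, toluene, −65 °C; (−)-MIB (10 mol%), then 14, −30 °C; aq. NH4Cl
Reagents that add atoms: none
Why: syn-Hydrozirconation places Zr on the less hindered methyl-bearing alkyne carbon C10 (fixing the E-C5=C10 geometry), Zr-to-Zn transmetalation gives 16, and its amino-alcohol-catalysed 1,2-addition to 14 is directed by (−)-MIB to the Si face of the aldehyde, which sets (R)-C1.

Step 10
Reactants: 17 tert-butyl (3R,4R,5E,7R)-7-hydroxy-6-methyl-9-[(2R)-oxiran-2-yl]-3-(prop-1-en-2-yl)-4-(triethylsilyloxy)non-5-enoate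
Product: 18 tert-butyl (3R,4R,5E,7R)-6-methyl-9-[(2R)-oxiran-2-yl]-3-(prop-1-en-2-yl)-4,7-bis(triethylsilyloxy)non-5-enoate
Conditions: TESCl, imidazole, DMAP (cat.), CH2Cl2, 0 °C
Reagents that add atoms: chlorotriethylsilane CC[Si](Cl)(CC)CC
Why: Silyl ether formation under mild basic conditions, with no Lewis acid present that could trigger attack of O1 on the oxirane; no stereocenter is affected.

Step 11
Reactants: 18 tert-butyl (3R,4R,5E,7R)-6-methyl-9-[(2R)-oxiran-2-yl]-3-(prop-1-en-2-yl)-4,7-bis(triethylsilyloxy)non-5-enoate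
Product: 19 tert-butyl 2-[4α-(hydroxymethyl)-10β-methyl-8-methylidene-1β,6α-bis(triethylsilyloxy)-5αH-trans-decalin-7β-yl]acetate
Conditions: Cp2TiCl2 (2.5 equiv), Mn dust, THF, rt, the Cp2TiCl solution added slowly to dilute 18; aq. NaH2PO4 work-up
Reagents that add atoms: none
Why: Cp2TiCl (trivalent titanium, made in the flask from Cp2TiCl2 and Mn) opens the oxirane homolytically at its more substituted carbon to the β-titanoxy secondary radical at C4, which adds to C5 of the E-alkene to form the C4–C5 bond; the tertiary C10 radical so formed adds to the CH2 terminus (C9) of the isopropenyl group, and the tertiary C8 radical loses a methyl hydrogen to a second Cp2TiCl to leave the exocyclic C8 methylene, while hydrolysis of the O–Ti bond frees the C15 alcohol. The closest known reaction type is the Nugent–RajanBabu reductive epoxide opening in its epoxypolyene radical-cascade form, which is used to make trans-decalin terpenoids. Ring A is closed 6-endo-trig by the C4–C5 bond and ring B 6-endo-trig by the C9–C10 bond, each radical attacking the less substituted alkene carbon. C5 and C10 arise by anti addition across the E-C5=C10 bond in a chair–chair transition state, which gives the trans fusion (5α-H, 10β-CH3); C4 is set by the equatorial CH2OTi group in the ring A chair; and the sense relative to C1, C6 and C7 is fixed by these existing centres, because only the transition state leading to 19 holds both OTES groups and the CH2CO2tBu group equatorial, with H6 in the alkene plane (allylic 1,3-strain towards the C10 methyl) so that C4 approaches C5 anti to C7. The step needs 6-endo over 5-exo closure twice (secured by the fully substituted inner alkene carbons C10 and C8), cyclization faster than reduction of the C4 radical (secured by slow addition of Cp2TiCl at high dilution) and exocyclic termination (the methyl hydrogens are the most accessible to the titanium reagent; minor endocyclic isomers are removed by chromatography).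

Step 12
Reactants: 19 tert-butyl 2-[4α-(hydroxymethyl)-10β-methyl-8-methylidene-1β,6α-bis(triethylsilyloxy)-5αH-trans-decalin-7β-yl]acetate
Product: 22 tert-butyl 2-[4α-(hydroxymethyl)-10β-methyl-8-methylidene-1β,6α-bis(triethylsilyloxy)-5αH-trans-decalin-7β-yl]prop-2-enoate, via Mannich base 20 (not isolated), via trimethylammonium iodide 21 (not isolated)
Conditions: LiN(iPr)2 (2.2 equiv), THF, −78 °C; CH2=NMe2+ I−, −78 → 0 °C; then MeI, MeOH, rt; then DBU, CH2Cl2, rt
Reagents that add atoms: N,N-dimethylmethyleneiminium iodide C=[N+](C)C.[I-]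
Why: Eschenmoser methylenation, in which the lithium ester enolate at C11 (formed beside the C15 alkoxide) is aminomethylated and quaternisation then E1cB elimination of 21 installs the C11=C13 methylene, the transient C11 stereocenter being destroyed.

Step 13
Reactants: 22 tert-butyl 2-[4α-(hydroxymethyl)-10β-methyl-8-methylidene-1β,6α-bis(triethylsilyloxy)-5αH-trans-decalin-7β-yl]prop-2-enoate
Product: 24 tert-butyl 2-[8β-hydroxy-4α-(hydroxymethyl)-10β-methyl-1β,6α-bis(triethylsilyloxy)-5αH-trans-decalin-7β-yl]prop-2-enoate, via C8 ketone 23 (not isolated)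
Conditions: O3 (1 equiv), CH2Cl2/MeOH, −78 °C; then NaBH4, −78 → 0 °C; neutral work-up
Reagents that add atoms: ozone [O-][O+]=O
Why: Chemoselective ozonolysis removes the electron-rich exocyclic C8 methylene far faster than the electron-poor acrylate, and NaBH4 then reduces ketone 23 from the α face, anti to the axial C10 methyl, to the axial 8β-alcohol as in reductions of 8-oxoeudesmanes, the tert-butyl ester resisting lactonisation.

Step 14
Reactants: 24 tert-butyl 2-[8β-hydroxy-4α-(hydroxymethyl)-10β-methyl-1β,6α-bis(triethylsilyloxy)-5αH-trans-decalin-7β-yl]prop-2-enoate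
Product: 25 tert-butyl 2-[4α-formyl-8β-hydroxy-10β-methyl-1β,6α-bis(triethylsilyloxy)-5αH-trans-decalin-7β-yl]prop-2-enoate
Conditions: TEMPO (cat.), PhI(OAc)2, CH2Cl2, rt
Reagents that add atoms: none
Why: TEMPO-catalysed oxidation is selective for the primary C15 alcohol over the hindered axial C8 alcohol and stops at the aldehyde, whose equatorial position at C4 is also the thermodynamic one.

Step 15
Reactants: 26 ethyl 2-(hydroxymethyl)prop-2-enoate
Product: 27 ethyl 2-[(tert-butyldimethylsilyloxy)methyl]prop-2-enoate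
Conditions: TBSCl, imidazole, CH2Cl2, 0 °C
Reagents that add atoms: tert-butylchlorodimethylsilane CC(C)(C)[Si](C)(C)Cl
Why: Silyl ether formation on the primary allylic alcohol; no stereocenter.

Step 16
Reactants: 27 ethyl 2-[(tert-butyldimethylsilyloxy)methyl]prop-2-enoate
Product: 28 2-[(tert-butyldimethylsilyloxy)methyl]prop-2-enoic acid
Conditions: LiOH, THF/H2O, 0 °C; then dilute HCl to pH 4
Reagents that add atoms: lithium hydroxide [Li+].[OH-]
Why: Ester saponification at 0 °C, where the primary TBS ether survives and hydroxide does not add in a conjugate sense; no stereocenter.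

Step 17
Reactants: 25 tert-butyl 2-[4α-formyl-8β-hydroxy-10β-methyl-1β,6α-bis(triethylsilyloxy)-5αH-trans-decalin-7β-yl]prop-2-enoate; 28 2-[(tert-butyldimethylsilyloxy)methyl]prop-2-enoic acid
Product: 29 tert-butyl 2-[8α-({2-[(tert-butyldimethylsilyloxy)methyl]prop-2-enoyl}oxy)-4α-formyl-10β-methyl-1β,6α-bis(triethylsilyloxy)-5αH-trans-decalin-7β-yl]prop-2-enoate
Conditions: PPh3, DIAD (premixed), toluene, 0 °C → rt
Reagents that add atoms: none
Why: Mitsunobu esterification displaces the axial 8β-oxyphosphonium group by SN2 attack of the carboxylate from the open α face, so the ester is installed with inversion as the equatorial 8α-acyloxy group.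

Step 18
Reactants: 29 tert-butyl 2-[8α-({2-[(tert-butyldimethylsilyloxy)methyl]prop-2-enoyl}oxy)-4α-formyl-10β-methyl-1β,6α-bis(triethylsilyloxy)-5αH-trans-decalin-7β-yl]prop-2-enoate
Product: 31 2-[4α-formyl-1β,6α-dihydroxy-8α-{[2-(hydroxymethyl)prop-2-enoyl]oxy}-10β-methyl-5αH-trans-decalin-7β-yl]prop-2-enoic acid (CNP0599450.1), via trimethylsilyl ester 30 (not isolated)
Conditions: TMSOTf, 2,6-lutidine, CH2Cl2, 0 °C; then HF·pyridine, pyridine, THF, 0 °C → rt
Reagents that add atoms: none
Why: TMSOTf/2,6-lutidine converts the tert-butyl ester into silyl ester 30 with loss of isobutene under non-protic conditions, and buffered HF·pyridine then cleaves the silyl ester, both TES ethers and the TBS ether (silyl cleavage) without acid strong enough to lactonise the 6-hydroxy-12-acid.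

**Compound list**

1 | 4-tert-butoxy-4-oxobutanoic acid (mono-tert-butyl succinate) | CC(C)(C)OC(=O)CCC(=O)O | starting material
2 | (4S)-4-benzyl-1,3-oxazolidin-2-one | O=C1N[C@@H](Cc2ccccc2)CO1 | starting material
3 | 4-tert-butoxy-4-oxobutanoic pivalic anhydride | CC(C)(C)OC(=O)CCC(=O)OC(=O)C(C)(C)C | intermediate (not isolated)
4 | (4S)-4-benzyl-3-(4-tert-butoxy-4-oxobutanoyl)-1,3-oxazolidin-2-one | CC(C)(C)OC(=O)CCC(=O)N1[C@@H](Cc2ccccc2)COC1=O | intermediate
5 | but-2-yn-1-ol | CC#CCO | starting material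
6 | but-2-ynal | CC#CC=O | intermediate
7 | dibutylboron (Z)-enolate of 4 | CC(C)(C)OC(=O)C/C=C(\OB(CCCC)CCCC)N1[C@@H](Cc2ccccc2)COC1=O | intermediate (not isolated)
8 | (4S)-4-benzyl-3-[(2S,3S)-2-(2-tert-butoxy-2-oxoethyl)-3-hydroxyhex-4-ynoyl]-1,3-oxazolidin-2-one | CC#C[C@@H](O)[C@H](CC(=O)OC(C)(C)C)C(=O)N1[C@@H](Cc2ccccc2)COC1=O | intermediate
9 | tert-butyl (3S,4S)-4-hydroxy-3-[methoxy(methyl)carbamoyl]hept-5-ynoate | CC#C[C@@H](O)[C@H](CC(=O)OC(C)(C)C)C(=O)N(C)OC | intermediate
10 | tert-butyl (3S,4S)-3-[methoxy(methyl)carbamoyl]-4-(triethylsilyloxy)hept-5-ynoate | CC#C[C@@H](O[Si](CC)(CC)CC)[C@H](CC(=O)OC(C)(C)C)C(=O)N(C)OC | intermediate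
11 | tert-butyl (3S,4S)-3-acetyl-4-(triethylsilyloxy)hept-5-ynoate | CC#C[C@@H](O[Si](CC)(CC)CC)[C@H](CC(=O)OC(C)(C)C)C(C)=O | intermediate
12 | tert-butyl (3R,4S)-3-(prop-1-en-2-yl)-4-(triethylsilyloxy)hept-5-ynoate | CC#C[C@@H](O[Si](CC)(CC)CC)[C@H](CC(=O)OC(C)(C)C)C(C)=C | intermediate
13 | (2R)-2-(but-3-en-1-yl)oxirane [(R)-1,2-epoxy-5-hexene] | C=CCC[C@@H]1CO1 | starting material
14 | 3-[(2R)-oxiran-2-yl]propanal | O=CCC[C@@H]1CO1 | intermediate
15 | alkenylzirconocene chloride: Cp2Zr(Cl) on C10 of the E-alkene from 12, H on C5 | C=C(C)[C@@H](CC(=O)OC(C)(C)C)[C@H](O[Si](CC)(CC)CC)/C=C(\C)[Zr](Cl)(C1C=CC=C1)C1C=CC=C1 | intermediate (not isolated)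
16 | alkenyl(methyl)zinc: MeZn on C10 of the same E-alkene | C=C(C)[C@@H](CC(=O)OC(C)(C)C)[C@H](O[Si](CC)(CC)CC)/C=C(\C)[Zn]C | intermediate (not isolated)
17 | tert-butyl (3R,4R,5E,7R)-7-hydroxy-6-methyl-9-[(2R)-oxiran-2-yl]-3-(prop-1-en-2-yl)-4-(triethylsilyloxy)non-5-enoate | C=C(C)[C@@H](CC(=O)OC(C)(C)C)[C@H](O[Si](CC)(CC)CC)/C=C(\C)[C@H](O)CC[C@@H]1CO1 | intermediate
18 | tert-butyl (3R,4R,5E,7R)-6-methyl-9-[(2R)-oxiran-2-yl]-3-(prop-1-en-2-yl)-4,7-bis(triethylsilyloxy)non-5-enoate | C=C(C)[C@@H](CC(=O)OC(C)(C)C)[C@H](O[Si](CC)(CC)CC)/C=C(\C)[C@H](O[Si](CC)(CC)CC)CC[C@@H]1CO1 | intermediate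
19 | trans-decalin: 1β-OTES, 4α-CH2OH, 5α-H, 6α-OTES, 7β-CH2CO2tBu, 10β-CH3, exocyclic C8=CH2 | C=C1C[C@]2(C)[C@@H]([C@@H](O[Si](CC)(CC)CC)[C@@H]1CC(=O)OC(C)(C)C)[C@H](CO)CC[C@H]2O[Si](CC)(CC)CC | intermediate
20 | Mannich base: 19 with CH2NMe2 on C11 (C11 epimers) | C=C1C[C@]2(C)[C@@H]([C@@H](O[Si](CC)(CC)CC)[C@@H]1C(CN(C)C)C(=O)OC(C)(C)C)[C@H](CO)CC[C@H]2O[Si](CC)(CC)CC | intermediate (not isolated)
21 | trimethylammonium iodide of 20 | C=C1C[C@]2(C)[C@@H]([C@@H](O[Si](CC)(CC)CC)[C@@H]1C(C[N+](C)(C)C)C(=O)OC(C)(C)C)[C@H](CO)CC[C@H]2O[Si](CC)(CC)CC.[I-] | intermediate (not isolated)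
22 | trans-decalin: as 19 but 7β-C(=CH2)CO2tBu | C=C1C[C@]2(C)[C@@H]([C@@H](O[Si](CC)(CC)CC)[C@@H]1C(=C)C(=O)OC(C)(C)C)[C@H](CO)CC[C@H]2O[Si](CC)(CC)CC | intermediate
23 | C8 ketone: as 22 but C8=O | O=C1C[C@]2(C)[C@@H]([C@@H](O[Si](CC)(CC)CC)[C@@H]1C(=C)C(=O)OC(C)(C)C)[C@H](CO)CC[C@H]2O[Si](CC)(CC)CC | intermediate (not isolated)
24 | 8β-alcohol (axial OH at C8), 4α-CH2OH | O[C@@H]1C[C@]2(C)[C@@H]([C@@H](O[Si](CC)(CC)CC)[C@@H]1C(=C)C(=O)OC(C)(C)C)[C@H](CO)CC[C@H]2O[Si](CC)(CC)CC | intermediate
25 | 8β-alcohol with 4α-CHO | O[C@@H]1C[C@]2(C)[C@@H]([C@@H](O[Si](CC)(CC)CC)[C@@H]1C(=C)C(=O)OC(C)(C)C)[C@H](C=O)CC[C@H]2O[Si](CC)(CC)CC | intermediate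
26 | ethyl 2-(hydroxymethyl)prop-2-enoate | C=C(CO)C(=O)OCC | starting material
27 | ethyl 2-[(tert-butyldimethylsilyloxy)methyl]prop-2-enoate | C=C(CO[Si](C)(C)C(C)(C)C)C(=O)OCC | intermediate
28 | 2-[(tert-butyldimethylsilyloxy)methyl]prop-2-enoic acid | C=C(CO[Si](C)(C)C(C)(C)C)C(=O)O | intermediate
29 | fully protected target: 8α-acyloxy ester, tert-butyl ester, two TES ethers, one TBS ether | C=C(CO[Si](C)(C)C(C)(C)C)C(=O)O[C@H]1C[C@]2(C)[C@@H]([C@@H](O[Si](CC)(CC)CC)[C@@H]1C(=C)C(=O)OC(C)(C)C)[C@H](C=O)CC[C@H]2O[Si](CC)(CC)CC | intermediate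
30 | trimethylsilyl ester of 29 (tert-butyl replaced by SiMe3) | C=C(CO[Si](C)(C)C(C)(C)C)C(=O)O[C@H]1C[C@]2(C)[C@@H]([C@@H](O[Si](CC)(CC)CC)[C@@H]1C(=C)C(=O)O[Si](C)(C)C)[C@H](C=O)CC[C@H]2O[Si](CC)(CC)CC | intermediate (not isolated)
31 | CNP0599450.1: 1β,6α-dihydroxy-8α-[2-(hydroxymethyl)acryloyloxy]-15-oxo-eudesm-11(13)-en-12-oic acid (5α-H, 4β-H, 7α-H, 10β-CH3) | C=C(CO)C(=O)O[C@H]1C[C@]2(C)[C@@H]([C@@H](O)[C@@H]1C(=C)C(=O)O)[C@H](C=O)CC[C@H]2O | target

**Step count.** Total: 18 steps. Longest linear sequence: 14 steps (steps 1, 3–7, 9–14, 17, 18).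

**Steps most likely to fail**

Step 11 (key cascade). The C4 radical may be reduced by a second Cp2TiCl before it reaches the hindered C5 (giving deoxygenation or simple reduction). The first addition may show poor facial selectivity relative to C1 and C6, and termination may give endocyclic alkene isomers. Fallback, from 18 back to 19: Meinwald rearrangement of the oxirane (Cr(TPP)OTf cat., CH2Cl2) would give tert-butyl (3R,4R,5E,7R)-6-methyl-11-oxo-3-(prop-1-en-2-yl)-4,7-bis(triethylsilyloxy)undec-5-enoate F1. An enamine single-electron-oxidation (SOMO) polyene bicyclization (chiral imidazolidinone·TFA salt, Cu(OTf)2, NaO2CCF3, iPrCN/DME) would then generate the C4 radical cation from the aldehyde itself. It should close rings A and B in the same 6-endo/6-endo sense and end by oxidation of the C8 radical to the exocyclic alkene, giving the decalin aldehyde F2. NaBH4 reduction of F2 returns to 19.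

Step 17 (inversion at C8). Formation of the oxyphosphonium at the hindered axial alcohol may be slow, and anti elimination towards C7 or C9 may compete with substitution. Fallback, from 25 back to 29: Tf2O/pyridine (−20 °C) would give the 8β-triflate F3. Displacement with Bu4NNO2 (toluene/DMF, 0 °C) and hydrolysis of the nitrite ester would give the inverted, equatorial 8α-alcohol F4. Carbodiimide esterification (EDC·HCl, DMAP, Steglich conditions) of F4 with 28 then proceeds with retention to 29. Any 8α-alcohol formed as a minor product in step 13 can be fed into the same esterification.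

Step 9 (C1–C10 bond). Regiocontrol in the hydrozirconation may be incomplete, facial selectivity in the zinc addition to an unbranched aldehyde may be low, and the oxirane may be opened by the alkoxide during work-up. Fallback, from 12 back to 17: hydrozirconation then iodination (Cp2Zr(H)Cl; I2) would give tert-butyl (3R,4S,5E)-6-iodo-3-(prop-1-en-2-yl)-4-(triethylsilyloxy)hept-5-enoate F5. Nozaki–Hiyama–Kishi coupling with 14 (CrCl2, NiCl2 cat., DMF) would give the C7-epimeric allylic alcohols F6. Dess–Martin oxidation would give the enone F7, and reagent-controlled CBS reduction ((S)-Me-CBS, catecholborane, −40 °C) sets the (7R)-carbinol and returns to 17.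

**Further compounds**

F1 | step 11 | tert-butyl (3R,4R,5E,7R)-6-methyl-11-oxo-3-(prop-1-en-2-yl)-4,7-bis(triethylsilyloxy)undec-5-enoate | C=C(C)[C@@H](CC(=O)OC(C)(C)C)[C@H](O[Si](CC)(CC)CC)/C=C(\C)[C@H](O[Si](CC)(CC)CC)CCCC=O
F2 | step 11 | decalin aldehyde: 19 with 4α-CHO in place of 4α-CH2OH | C=C1C[C@]2(C)[C@@H]([C@@H](O[Si](CC)(CC)CC)[C@@H]1CC(=O)OC(C)(C)C)[C@H](C=O)CC[C@H]2O[Si](CC)(CC)CC
F3 | step 17 | 8β-trifluoromethanesulfonate of 25 | O=S(=O)(O[C@@H]1C[C@]2(C)[C@@H]([C@@H](O[Si](CC)(CC)CC)[C@@H]1C(=C)C(=O)OC(C)(C)C)[C@H](C=O)CC[C@H]2O[Si](CC)(CC)CC)C(F)(F)F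
F4 | step 17 | 8α-alcohol (C8 epimer of 25) | O[C@H]1C[C@]2(C)[C@@H]([C@@H](O[Si](CC)(CC)CC)[C@@H]1C(=C)C(=O)OC(C)(C)C)[C@H](C=O)CC[C@H]2O[Si](CC)(CC)CC
F5 | step 9 | tert-butyl (3R,4S,5E)-6-iodo-3-(prop-1-en-2-yl)-4-(triethylsilyloxy)hept-5-enoate | C=C(C)[C@@H](CC(=O)OC(C)(C)C)[C@H](O[Si](CC)(CC)CC)/C=C(\C)I
F6 | step 9 | tert-butyl (3R,4R,5E,7RS)-7-hydroxy-6-methyl-9-[(2R)-oxiran-2-yl]-3-(prop-1-en-2-yl)-4-(triethylsilyloxy)non-5-enoate (C7 epimers) | C=C(C)[C@@H](CC(=O)OC(C)(C)C)[C@H](O[Si](CC)(CC)CC)/C=C(\C)C(O)CC[C@@H]1CO1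
F7 | step 9 | tert-butyl (3R,4R,5E)-6-methyl-9-[(2R)-oxiran-2-yl]-7-oxo-3-(prop-1-en-2-yl)-4-(triethylsilyloxy)non-5-enoate | C=C(C)[C@@H](CC(=O)OC(C)(C)C)[C@H](O[Si](CC)(CC)CC)/C=C(\C)C(=O)CC[C@@H]1CO1
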